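The earlier runs and the new flask are calculated with constants of no real substance, and the scatter is random.

Early on, the south run (1.5 M free monomer, 1.7 mol% initiator) takes up 0.0960 /d of the free monomer charged, but between its last two readings the uptake is 0.0380 /d. The last reading is taken as close to the end of growth, which is an assumption. The readings carry a scatter of 1 percentage point.

- south (time / d: monomer in chains / %): 0.500: 4.8; 1.04: 8.6; 1.67: 14.8; 2.08: 16.2; 2.50: 20.8; 3.00: 20.7; 4.00: 24.5

(readings scatter by 1 percentage point)

The next run is to be one of two recipes: Saturday's, with 1.5 M free monomer, or Thursday's, with 0.40 M, both at 2.6 mol% initiator for 10 d.

* which of the two ends with the longer chains by the average number of monomer units in a chain (chains begun, living or dead) ("neither" if they lie within 10%) (Saturday's / Thursday's / neither)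
* average number of monomer units in a chain (chains begun, living or dead) at the end, Saturday's
* average number of monomer units in a chain (chains begun, living or dead) at the end, Thursday's

The choice hangs on a count of turnovers. The average length (number-average degree of polymerisation) is monomer in chains over chains begun. If each initiator begins one chain, that is the share in chains divided by the loading, and the last south reading gives 14.4 units per chain. If a chain adds units in proportion to [free monomer], whatever the loading, dividing by the south charge gives 9.61 /M, the turnover count: units per chain begun for each mole per litre of free monomer charged. Both assumptions are guesses, since no earlier run shows the number of chains or changes a charge.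

The count gives 14.4 for Saturday's and 3.84 for Thursday's, less than Saturday's. So the next flask is charged as Saturday's, and Thursday's dilution is dropped.

The forecast, on its own reckoning, also names Saturday's, with 16 (11 to 22) units per chain for Saturday's and 4 (0 to 8) for Thursday's: “Saturday's wins either way”.

The longer chains end in Saturday's, with 16.1 units per chain for Saturday's and 3.78 for Thursday's.

    free monomer + initiator → living end + monomer in chains (k = 0.00220 /M/min)
    free monomer + living end → monomer in chains + living end, rate k2*[living end]*[free monomer] (k = 0.00340 /M/min)
    monomer in chains + living end → free monomer + living end, rate k3*[living end] as long as [monomer in chains] is above zero (k = 2.90 × 10⁻⁴ /min)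
    free monomer → uncatalysed product (k = 1.30 × 10⁻⁴ /min)

Divided by the charge of free monomer, these lengths are 10.7 /M for Saturday's and 9.45 /M for Thursday's, against the turnover count of 9.61 /M. A neighbouring flask is Saturday's recipe with 2.5 M free monomer, the loading and time held. The count gives it 24.0 units per chain, and the neighbouring flask gives 21.8, or 8.72 /M when divided by its charge. After 10.0 d its monomer in chains stands at 56.7% of the free monomer charged, more than its uncatalysed product at 40.5%.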